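The constants stand for no real mixture; the flask was simulated.

If the solid substrate in this flask lasts, it holds c(dissolved substrate) at its solubility, and the coupling partner then sees a constant concentration of its reaction partner.

solid substrate 0.50 mM; coupling partner 0.350 mM; time 20 s

    solid substrate ⇌ dissolved substrate, rate k1*(cs1 - [dissolved substrate]) while solid is left; crystals form when [dissolved substrate] > cs1 (cs1 = 0.21 mM, k1 = 0.503 /s)
    dissolved substrate + coupling partner ⇌ target (K2 = 2800 /M, k2 = 48800 /M/s)
    solid product ⇌ target, rate k3*(cs3 - [target]) while solid is left; crystals form when [target] > cs3 (cs3 = 0.17 mM, k3 = 1.32 /s)

- amount of target and solid product together at 20 s, in percent of the solid substrate charged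
- the change that raises the amount of target and solid product together at 20 s, in percent of the solid substrate charged most ("none" if none brings more than 2 percentage points) (south-west / west / north-west / north / none)
- amount of target and solid product together at 20 s, in percent of the solid substrate charged, after north-west

- south-west: doubling the solubility in step 1, all else as stated
- west: doubling the solubility in step 3, all else as stated
- north-west: doubling the dissolution coefficient of step 1, all else as stated
- north: doubling the amount of coupling partner, all else as stated

- what is said of target includes solid product
- solid substrate, solid product is a solid; its amount is given per volume of the solution
- at the start none of the solid substrate is in solution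
- run time (flask): 20 s

We keep the books on the coupling partner, the limiting reagent, because its 0.350 mM stands below the 0.50 mM of solid substrate and step 2 uses them one to one. Step 2 relaxes at 34.5 /s, far faster than dissolution at 0.503 /s, so we hold it at equilibrium. With c(dissolved substrate) at 0.21 mM, the part of the coupling partner in the target is the bound share, K2·cs1/(1+K2·cs1), which is 37.0%.

The first entry is therefore 0.130 mM bound as target, and the second is 0.220 mM unbound. Solid product gets no entry, because c(target) stays below 0.17 mM. The solid lasts, because solution and target together take 0.340 mM.

Is 20 s long enough? Dissolution fills the solution and the target together, and the curve of target against c(dissolved substrate) bends. Its mean slope 0.617 gives a time constant of 3.21 s. The steeper starting slope gives 3.94 s, and 20 s is still 5.08 of those, leaving a gap of 0.624%.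

So we commit to y = 25.9%, and to the same after north-west, since k1 is absent from the share. West touches no entry. North doubles the coupling partner, and the same share then gives 0.260 mM of target, above the 0.17 mM of step 3, so crystals form and the gain of 26 percentage points from doubling the entry is a figure on paper. South-west raises the share to 54.0%, worth 12 points on paper, though its books ask for 0.609 mM of substrate. We choose north.

The forecast gives 25.9% (from 25.5% to 26.3%), 25.9% after north-west, and north, in its words: “North-west only gets there faster”.

The simulation gives 25.9%, then 25.9% after north-west, and north as best, with 41 points against 7.8 points for south-west. Left to 200 s, this flask reads 25.9%. Its unbound coupling partner at 20.0 s, 63.0%, matches the 63.0% that the bound share leaves. A neighbour flask holds 0.21 mM of coupling partner, and the same share gives 0.0777 mM of target, or 15.5% of the solid substrate charged. That flask gives 15.5%, with 63% of its coupling partner unbound.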